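**Retrosynthetic overview**

- Numbering: ring C1 (bears the chain), C2 (OAc), C3 (O-angelate), C4 (OH, Me), C5 (Cl), C6 (CH2); chain C7 (=C14H2), C8 (O-angelate), C9, C10–C11 (epoxide).
- Feature: the carbocycle C1–C6 with the C4 methyl group and the cis C2/C3 oxygens is the microbial cis-dihydrodiol of toluene, and the C1–C7 bond is cis and vicinal to the C2 oxygen, so C7 can be delivered from that oxygen.
- Late stage: oxirane by catalyst-controlled epoxidation of a prenyl alkene; acetate placed after the two angelates; the three oxygens are told apart as silyl ether (O2, the former lactone oxygen), PMB ether (O3) and ketone (C8, reduced under reagent control).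
- Middle stage: C9–C11 by allylation of the C8 lactol and cross-metathesis; C4–OH/C5–Cl by chlorohydroxylation of C4=C5; C14 by α-methylenation of the C8 lactone.
- Ring order: the cyclohexane comes from the arene diol; the only ring built is the temporary five-membered acetal O2–C8–C7–C1–C2, closed by bromoacetal radical cyclisation onto the diene; the oxirane is formed last.

Key step: step 4

Remark on the chemistry: acetal and lactol carbons and the C8 carbinol before its oxidation are carried as epimer mixtures, because these centres are destroyed or reset later; the L-fructose-derived epoxidation ketone is taken as accessible from L-sorbose.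

**Route**

Step 1
Reactants: 1 (1S,2R)-3-methylcyclohexa-3,5-diene-1,2-diol; 2 4-methoxybenzaldehyde dimethyl acetal
Product: 3 cis-fused 4-methoxybenzylidene acetal of the diol (both epimers at the acetal carbon)
Conditions: 2 (1.2 equiv), camphorsulfonic acid (2 mol %), CH2Cl2, −20 to 0 °C; Et3N quench
Reagents that add atoms: 4-methoxybenzaldehyde dimethyl acetal (2), COc1ccc(cc1)C(OC)OC
Why: Acid-catalysed transacetalisation of a cis-1,2-diol is fast, the catalytic weak acid at low temperature should avoid dehydration of the dienediol to a cresol, and no ring stereocentre is touched.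

Step 2
Reactants: 3 4-methoxybenzylidene acetal
Product: 4 (1S,6R)-6-[(4-methoxybenzyl)oxy]-5-methylcyclohexa-2,4-dien-1-ol (PMB on O3, free C2 hydroxyl)
Conditions: iBu2AlH (2.5 equiv), CH2Cl2, −78 to −40 °C; aq. potassium sodium tartrate (KNaC4H4O6)
Reagents that add atoms: none
Why: Regioselective reductive opening of an arylidene acetal by iBu2AlH, in which aluminium binds the more accessible oxygen O2 (remote from the methyl-bearing C4), that C–O bond breaks and hydride reduces the oxocarbenium ion, so the PMB group should stay on the hindered O3 without change at C2 or C3.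

Step 3
Reactants: 4 mono-PMB dienol; 5 ethyl vinyl ether; 6 N-bromosuccinimide
Product: 7 2-bromo-1-ethoxyethyl acetal at O2 (PMB on O3; both acetal epimers)
Conditions: 5 (5 equiv), 6 (1.2 equiv), CH2Cl2, −40 to 0 °C, dark
Reagents that add atoms: ethyl vinyl ether (5), C=COCC; N-bromosuccinimide (6), O=C1CCC(=O)N1Br
Why: Haloacetalisation, in which N-bromosuccinimide reacts far faster with the electron-rich vinyl ether than with the diene and the bromo-oxocarbenium ion is captured by the C2 hydroxyl, gives the radical precursor with an inconsequential acetal centre.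

Step 4
Reactants: 7 bromoacetal
Product: 8 cis-fused bicyclic ethyl acetal (ring O2–C8(OEt)–C7H2–C1–C2; PMB on O3; C4=C5 alkene; both acetal epimers)
Conditions: Bu3SnH (1.3 equiv, syringe pump over 6 h), AIBN (0.15 equiv), benzene, 80 °C, 0.01 M
Reagents that add atoms: none
Why: The stannyl radical abstracts bromine from 7, and the primary C7 radical, held under C1 by the two-atom O2–C8 tether, adds to the diene terminus C1 to give an allyl radical over C4–C5–C6 that is reduced by Bu3SnH, which regenerates the chain carrier. This is the Ueno–Stork bromoacetal radical cyclisation, applied here to a cyclohexadiene. The one ring closed is the 2-ethoxytetrahydrofuran O2–C8–C7–C1–C2, formed in the 5-exo-trig mode, since 6-endo attack at C6 would give a non-allylic radical through a more strained transition state. The new stereocentre C1 is controlled by the tether, because a five-membered ring spanning C1 and C2 can only close cis, so C7 arrives on the face of O2 as the target requires. The step needs ring closure before reduction (slow stannane addition, high dilution) and hydrogen capture at C6 rather than C4, which should be favoured because C4 carries the methyl group and is flanked by the C3 PMB ether, so the trisubstituted C4=C5 alkene is kept. The acetal carbon C8 stays a mixture that steps 5 and 6 remove.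

Step 5
Reactants: 8 bicyclic ethyl acetal
Product: 9 bicyclic lactol (C8–OH, anomer mixture)
Conditions: 1 M HCl, THF, 0 °C to rt
Reagents that add atoms: water, O
Why: Acid-catalysed hydrolysis of the mixed cyclic acetal gives the lactol under conditions that should leave the PMB ether and the trisubstituted alkene untouched, with no ring stereocentre involved.

Step 6
Reactants: 9 bicyclic lactol
Product: 10 cis-fused γ-lactone (C8=O; PMB on O3; C4=C5)
Conditions: nPr4N[RuO4] (5 mol %), N-methylmorpholine N-oxide (1.5 equiv), 4 Å molecular sieves, CH2Cl2, rt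
Reagents that add atoms: none
Why: Ley–Griffith oxidation converts a lactol into the lactone under neutral conditions compatible with the electron-rich benzyl ether and the alkene, and it removes the C8 epimer mixture.

Step 7
Reactants: 10 γ-lactone; 11 N,N-dimethylmethyleneiminium iodide (Eschenmoser's salt); 12 iodomethane
Product: 15 α-methylene lactone (C7=C14H2; PMB on O3; C4=C5), via Mannich base 13 (not isolated), via trimethylammonium iodide 14 (not isolated)
Conditions: LiN(iPr)2 (1.15 equiv), THF, −78 °C; 11 (2 equiv), −78 °C to rt; then 12 (10 equiv), MeOH, rt; then sat. aq. NaHCO3, CH2Cl2, rt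
Reagents that add atoms: N,N-dimethylmethyleneiminium iodide (11), C=[N+](C)C.[I-]; iodomethane (12), CI (its methyl group is held only by 14 and leaves with trimethylamine)
Why: Eschenmoser α-methylenation, in which the lactone lithium enolate is aminomethylated at C7 (Mannich reaction) and quaternisation followed by mild-base elimination gives the exocyclic C7=C14 alkene, removes the transient C7 stereocentre, and hydrogen carbonate should avoid migration of the double bond into the ring.

Step 8
Reactants: 15 α-methylene lactone; 16 N-chlorosuccinimide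
Product: 17 chlorohydrin lactone (C4–OH cis to O3, C5–Cl trans to it; PMB on O3)
Conditions: 16 (1.15 equiv), acetone/H2O (4:1), 0 °C to rt, dark
Reagents that add atoms: N-chlorosuccinimide (16), O=C1CCC(=O)N1Cl; water, O
Why: Electrophilic chlorohydroxylation (halohydrin formation), in which Cl+ attacks the only electron-rich alkene from the convex face opposite the three cis substituents on C1, C2 and C3 and water opens the chloronium ion at the tertiary C4 from the other face (Markovnikov and trans-diaxial, through the chair that keeps C7 and O3 equatorial), should set C4–OH on the face of O3 and C5–Cl on the opposite face, the conjugated C7=C14 alkene being inert.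

Step 9
Reactants: 17 chlorohydrin lactone
Product: 18 α-methylene lactol (C8–OH, anomer mixture)
Conditions: iBu2AlH (2.4 equiv), CH2Cl2, −78 °C; aq. potassium sodium tartrate
Reagents that add atoms: none
Why: Partial reduction of a lactone to the lactol by iBu2AlH at −78 °C proceeds by 1,2-attack on the α-methylene lactone through a tetrahedral aluminium alkoxide that is stable at this temperature, with one equivalent consumed by the tertiary hydroxyl and the secondary chloride inert.

Step 10
Reactants: 18 α-methylene lactol; 19 allylmagnesium bromide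
Product: 20 allyl diol (C2–OH and C8–OH, C8 epimer mixture)
Conditions: 19 (5 equiv), THF, −78 to −20 °C; sat. aq. NH4Cl at −20 °C
Reagents that add atoms: allylmagnesium bromide (19), C=CC[Mg]Br
Why: Grignard 1,2-addition to the ring-opened hydroxy-enal form of the lactol forms C8–C9 with no regiochemical ambiguity for the allyl reagent, the C8 epimers are erased in step 12, and the bromomagnesium alkoxide of the tertiary chlorohydrin should not close to an epoxide at or below −20 °C.

Step 11
Reactants: 20 allyl diol; 21 2-methylbut-2-ene
Product: 22 prenyl diol (C10=C11Me2)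
Conditions: RuCl2(=CHPh)(PCy3)(H2IMes) (second-generation Grubbs catalyst, 5 mol %), 21/CH2Cl2 (1:1), 35 °C, sealed tube
Reagents that add atoms: 2-methylbut-2-ene (21), CC=C(C)C
Why: Olefin cross-metathesis of the terminal vinyl group with 2-methylbut-2-ene gives the trisubstituted prenyl terminus, the hindered 1,1-disubstituted C7=C14 alkene should not engage the ruthenium carbene, and free hydroxyls are tolerated.

Step 12
Reactants: 22 prenyl diol
Product: 23 hydroxy enone (C8 ketone conjugated with C7=C14; free C2–OH)
Conditions: activated MnO2 (20 equiv), CH2Cl2, rt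
Reagents that add atoms: none
Why: Chemoselective MnO2 oxidation of the allylic C8 alcohol in the presence of the non-allylic C2 and tertiary C4 hydroxyls converts both C8 epimers into one enone, which should stay open-chain because hemiketal formation with the C2 hydroxyl would cost the enone conjugation.

Step 13
Reactants: 23 hydroxy enone; 24 triethylsilyl trifluoromethanesulfonate
Product: 25 enone with triethylsilyl ether on O2
Conditions: 24 (1.1 equiv), 2,6-lutidine (2 equiv), CH2Cl2, −78 °C
Reagents that add atoms: triethylsilyl trifluoromethanesulfonate (24), CC[Si](CC)(CC)OS(=O)(=O)C(F)(F)F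
Why: Silylation with a silyl triflate and a hindered non-nucleophilic base at −78 °C protects the secondary C2 hydroxyl much faster than the tertiary C4 hydroxyl and without conjugate addition to the vinyl ketone, masking the oxygen that will carry the acetate.

Step 14
Reactants: 25 silyl-protected enone
Product: 26 (8S)-allylic alcohol (silyl ether on O2, PMB on O3)
Conditions: (R)-2-methyl-CBS-oxazaborolidine (0.3 equiv), catecholborane (3 equiv), toluene, −78 °C; MeOH, then pH 7 buffer
Reagents that add atoms: none
Why: Corey–Bakshi–Shibata reduction, with the α-branched alkenyl group as the large and the CH2-prenyl group as the small substituent, should give the (8S)-alcohol from the (R)-oxazaborolidine by reagent control, and catecholborane at −78 °C reduces the carbonyl 1,2 without hydroborating the alkenes.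

Step 15
Reactants: 26 (8S)-allylic alcohol
Product: 27 triol (free C3–OH, C4–OH and C8–OH; silyl ether on O2)
Conditions: DDQ (1.3 equiv), CH2Cl2/pH 7 phosphate buffer (10:1), 0 °C
Reagents that add atoms: none
Why: Oxidative cleavage of the PMB ether by DDQ in buffered wet CH2Cl2 frees the C3 hydroxyl while the silyl ether, the chlorohydrin and the alkenes survive, the unactivated allylic C8 alcohol being oxidised much more slowly than the ether is cleaved.

Step 16
Reactants: 27 triol; 28 angelic acid ((Z)-2-methylbut-2-enoic acid)
Product: 29 C3,C8-bis-angelate (silyl ether on O2, free tertiary C4–OH)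
Conditions: 28 (6 equiv), 2,4,6-trichlorobenzoyl chloride (6 equiv), Et3N (7 equiv), toluene, rt, 2 h; then 27, 75 °C
Reagents that add atoms: angelic acid (28), C/C=C(/C)C(=O)O
Why: Yamaguchi-type acylation through the preformed mixed anhydride of angelic and 2,4,6-trichlorobenzoic acid, run without a nucleophilic catalyst, is the established way to esterify hindered secondary alcohols with retention of the Z geometry, so both secondary hydroxyls (C3, C8) should react while the tertiary C4 hydroxyl does not, and with O2 still silylated no acyl migration is possible.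

Step 17
Reactants: 29 silylated bis-angelate
Product: 30 bis-angelate with free C2–OH
Conditions: HF·pyridine, pyridine, THF, 0 °C
Reagents that add atoms: none
Why: Fluoride-mediated desilylation with buffered HF·pyridine removes the secondary triethylsilyl ether under mildly acidic conditions that should not cleave or migrate the angelates, close the chlorohydrin or touch the alkenes.

Step 18
Reactants: 30 bis-angelate alcohol; 31 acetic anhydride
Product: 32 C2-acetate bis-angelate (des-epoxy target with C10=C11 alkene)
Conditions: 31 (3 equiv), pyridine, DMAP (0.1 equiv), CH2Cl2, 0 °C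
Reagents that add atoms: acetic anhydride (31), CC(=O)OC(C)=O
Why: DMAP-catalysed acetylation of the secondary C2 hydroxyl at 0 °C is much faster than acylation of the tertiary C4 hydroxyl or migration of the neighbouring hindered angelate, so the acetate is placed last and at one position only.

Step 19
Reactants: 32 des-epoxy target
Product: 33 CNP0313121.1 (ring 1R,2S,3S,4S,5S; chain 8S,10S in the working numbering)
Conditions: L-fructose-derived Shi ketone (1,2:4,5-di-O-isopropylidene-β-L-erythro-2,3-hexodiulo-2,6-pyranose, 0.5 equiv), KHSO5 (as 2KHSO5·KHSO4·K2SO4, 1.5 equiv), K2CO3, Bu4NHSO4 (cat.), MeCN/dimethoxymethane–aq. Na2B4O7/Na2EDTA buffer, pH about 10, 0 °C, short reaction time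
Reagents that add atoms: potassium peroxymonosulfate, [K+].[O-]S(=O)(=O)OO
Why: Shi asymmetric epoxidation, in which the chiral dioxirane reacts with the electron-rich trisubstituted C10=C11 alkene and not with the conjugated angelates or the hindered 1,1-disubstituted C7=C14 alkene, should set (10S) by catalyst control through the spiro transition state, since the usual D-fructose-derived ketone gives R at such CH carbons and its enantiomer is used here.

**Compound list**

1 | (1S,2R)-3-methylcyclohexa-3,5-diene-1,2-diol | C1=CC=C(C)[C@@H](O)[C@H]1O | starting material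
2 | 4-methoxybenzaldehyde dimethyl acetal | COc1ccc(cc1)C(OC)OC | starting material
3 | (3aR,7aS)-2-(4-methoxyphenyl)-4-methyl-3a,7a-dihydro-1,3-benzodioxole, both epimers at the acetal carbon | C1=CC=C(C)[C@H]2OC(c3ccc(OC)cc3)O[C@@H]12 | intermediate
4 | (1S,6R)-6-[(4-methoxybenzyl)oxy]-5-methylcyclohexa-2,4-dien-1-ol | C1=CC=C(C)[C@@H](OCc2ccc(OC)cc2)[C@H]1O | intermediate
5 | ethyl vinyl ether | C=COCC | starting material
6 | N-bromosuccinimide | O=C1CCC(=O)N1Br | starting material
7 | 2-bromo-1-ethoxyethyl acetal of the hydroxyl of 4 (PMB on O3, both acetal epimers) | C1=CC=C(C)[C@@H](OCc2ccc(OC)cc2)[C@H]1OC(CBr)OCC | intermediate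
8 | cis-fused 2-ethoxy-7-[(4-methoxybenzyl)oxy]-6-methyl-2,3,3a,4,7,7a-hexahydrobenzofuran (C7 and O2 cis on the ring, C4=C5, both acetal epimers) | CCOC1C[C@H]2CC=C(C)[C@@H](OCc3ccc(OC)cc3)[C@H]2O1 | intermediate
9 | lactol of 8 (2-hydroxy in place of 2-ethoxy, anomer mixture) | OC1C[C@H]2CC=C(C)[C@@H](OCc3ccc(OC)cc3)[C@H]2O1 | intermediate
10 | cis-fused 7-[(4-methoxybenzyl)oxy]-6-methyl-3a,4,7,7a-tetrahydrobenzofuran-2(3H)-one | O=C1C[C@H]2CC=C(C)[C@@H](OCc3ccc(OC)cc3)[C@H]2O1 | intermediate
11 | N,N-dimethylmethyleneiminium iodide (Eschenmoser's salt) | C=[N+](C)C.[I-] | starting material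
12 | iodomethane | CI | starting material
13 | 3-[(dimethylamino)methyl] derivative of lactone 10 (C7 epimers) | O=C1C(CN(C)C)[C@H]2CC=C(C)[C@@H](OCc3ccc(OC)cc3)[C@H]2O1 | intermediate (not isolated)
14 | trimethylammonium iodide of 13 | O=C1C(C[N+](C)(C)C)[C@H]2CC=C(C)[C@@H](OCc3ccc(OC)cc3)[C@H]2O1.[I-] | intermediate (not isolated)
15 | 3-methylene lactone (C7=C14H2; PMB on O3; C4=C5) | O=C1C(=C)[C@H]2CC=C(C)[C@@H](OCc3ccc(OC)cc3)[C@H]2O1 | intermediate
16 | N-chlorosuccinimide | O=C1CCC(=O)N1Cl | starting material
17 | chlorohydrin of 15: C5–Cl, C4–OH (OH cis to O3, Cl trans), methylene lactone retained | O=C1C(=C)[C@H]2C[C@H](Cl)[C@@](C)(O)[C@@H](OCc3ccc(OC)cc3)[C@H]2O1 | intermediate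
18 | lactol of 17 (C8–OH, anomer mixture) | OC1C(=C)[C@H]2C[C@H](Cl)[C@@](C)(O)[C@@H](OCc3ccc(OC)cc3)[C@H]2O1 | intermediate
19 | allylmagnesium bromide | C=CC[Mg]Br | starting material
20 | allyl diol: ring C2–OH, chain C8–OH (epimers) bearing CH2CH=CH2, C7=C14H2 | C=CCC(O)C(=C)[C@H]1C[C@H](Cl)[C@@](C)(O)[C@@H](OCc2ccc(OC)cc2)[C@H]1O | intermediate
21 | 2-methylbut-2-ene | CC=C(C)C | starting material
22 | prenyl diol (as 20 with CH2CH=CMe2) | CC(C)=CCC(O)C(=C)[C@H]1C[C@H](Cl)[C@@](C)(O)[C@@H](OCc2ccc(OC)cc2)[C@H]1O | intermediate
23 | hydroxy enone (C8 ketone, free C2–OH) | CC(C)=CCC(=O)C(=C)[C@H]1C[C@H](Cl)[C@@](C)(O)[C@@H](OCc2ccc(OC)cc2)[C@H]1O | intermediate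
24 | triethylsilyl trifluoromethanesulfonate | CC[Si](CC)(CC)OS(=O)(=O)C(F)(F)F | starting material
25 | enone with triethylsilyl ether on O2 | CC(C)=CCC(=O)C(=C)[C@H]1C[C@H](Cl)[C@@](C)(O)[C@@H](OCc2ccc(OC)cc2)[C@H]1O[Si](CC)(CC)CC | intermediate
26 | (8S)-allylic alcohol (silyl ether on O2, PMB on O3) | CC(C)=CC[C@H](O)C(=C)[C@H]1C[C@H](Cl)[C@@](C)(O)[C@@H](OCc2ccc(OC)cc2)[C@H]1O[Si](CC)(CC)CC | intermediate
27 | triol with free C3–OH, C4–OH, C8–OH (silyl ether on O2) | CC(C)=CC[C@H](O)C(=C)[C@H]1C[C@H](Cl)[C@@](C)(O)[C@@H](O)[C@H]1O[Si](CC)(CC)CC | intermediate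
28 | angelic acid, (Z)-2-methylbut-2-enoic acid | C/C=C(/C)C(=O)O | starting material
29 | C3,C8-bis-angelate (silyl ether on O2) | CC(C)=CC[C@H](OC(=O)/C(C)=C\C)C(=C)[C@H]1C[C@H](Cl)[C@@](C)(O)[C@@H](OC(=O)/C(C)=C\C)[C@H]1O[Si](CC)(CC)CC | intermediate
30 | C3,C8-bis-angelate with free C2–OH | CC(C)=CC[C@H](OC(=O)/C(C)=C\C)C(=C)[C@H]1C[C@H](Cl)[C@@](C)(O)[C@@H](OC(=O)/C(C)=C\C)[C@H]1O | intermediate
31 | acetic anhydride | CC(=O)OC(C)=O | starting material
32 | C2-acetate C3,C8-bis-angelate with C10=C11 alkene (des-epoxy target) | CC(C)=CC[C@H](OC(=O)/C(C)=C\C)C(=C)[C@H]1C[C@H](Cl)[C@@](C)(O)[C@@H](OC(=O)/C(C)=C\C)[C@H]1OC(C)=O | intermediate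
33 | CNP0313121.1 | C=C([C@H](C[C@@H]1OC1(C)C)OC(=O)/C(C)=C\C)[C@H]1C[C@H](Cl)[C@@](C)(O)[C@@H](OC(=O)/C(C)=C\C)[C@H]1OC(C)=O | target

**Step count and risks**

Total step count: 19. Longest linear sequence: 19 steps (1 to 33); all other inputs are commercial.

Steps most likely to fail:

1. Step 4 (key step). What may go wrong: hydrogen transfer to the methyl-bearing terminus C4 of the allyl radical, which puts the alkene at C5=C6. Less likely are a 1,5-hydrogen shift from C3–H followed by aromatisation, or reduction before ring closure. The fallback sets out from 7 and comes back at 8, and fixes the alkene position thermodynamically instead of kinetically. The cyclisation is run as in step 4 and the unseparated mixture of 8 and its regioisomer, the C5=C6 bicyclic acetal with C4–H F1, is treated with DDQ in buffered wet CH2Cl2. This gives the C3 allylic alcohol F2 from 8 and the homoallylic alcohol F3 from F1. Dess–Martin periodinane then gives the conjugated C3 enone F4 from F2 and the β,γ-unsaturated ketone F5 from F3. DBU in CH2Cl2 moves the C5=C6 bond of F5 into conjugation, so both series converge on F4. Luche reduction (NaBH4, CeCl3·7H2O, MeOH, −78 °C) should deliver hydride to the convex face, anti to the C2 oxygen, and return the cis alcohol F2 as a single alkene isomer. 4-Methoxybenzyl trichloroacetimidate with catalytic La(OTf)3 then gives 8.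

2. Step 8. What may go wrong: ene-type allylic chlorination with loss of a methyl hydrogen (exocyclic alkene), or water capture at the wrong carbon or from the wrong face. The fallback sets out from 15 and comes back at 17, and replaces the chloronium route by hydroxyl-directed epoxidation and chloride opening. DDQ in buffered wet CH2Cl2 removes the PMB group to give the allylic alcohol lactone F6. VO(acac)2 (cat.) with tBuOOH in CH2Cl2 at 0 °C epoxidises C4=C5 on the face of the C3 hydroxyl to give the epoxy alcohol F7. Ti(OiPr)4 with Et2NH2Cl, the titanium-mediated opening of a 2,3-epoxy alcohol at the carbon distal to the carbinol, should deliver chloride to the secondary C5 with inversion (also the trans-diaxial mode) and give the chlorodiol lactone F8. 4-Methoxybenzyl trichloroacetimidate with catalytic La(OTf)3 etherifies the secondary C3 hydroxyl in preference to the tertiary C4 hydroxyl and gives 17.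

3. Step 16. What may go wrong: slow acylation of the flanked C3 hydroxyl, with drift of the activated angeloyl unit from Z to E under forcing conditions. The fallback sets out from 27 and comes back at 29, and builds the Z alkene on the ester instead of transferring a preformed angeloyl group. Both secondary hydroxyls are esterified with 2-(diphenoxyphosphoryl)propanoic acid (N,N′-dicyclohexylcarbodiimide, cat. DMAP, CH2Cl2) to give the C3,C8-bis(phosphonopropanoate) F9. Ando's Z-selective Horner–Wadsworth–Emmons reaction with acetaldehyde (NaI, DBU, THF, 0 °C; a base too weak to deprotonate the tertiary chlorohydrin alcohol) then gives 29.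

**Further compounds**

F1 | step 4 | C5=C6 regioisomer of 8 with C4–H (bicyclic ethyl acetal, PMB on O3) | CCOC1C[C@H]2C=CC(C)[C@@H](OCc3ccc(OC)cc3)[C@H]2O1
F2 | step 4 | C3 allylic alcohol of 8 (PMB removed, C4=C5) | CCOC1C[C@H]2CC=C(C)[C@@H](O)[C@H]2O1
F3 | step 4 | C3 alcohol of F1 (C5=C6, C4–H) | CCOC1C[C@H]2C=CC(C)[C@@H](O)[C@H]2O1
F4 | step 4 | conjugated C3 enone (C3=O, C4=C5) of the bicyclic ethyl acetal | CCOC1C[C@H]2CC=C(C)C(=O)[C@H]2O1
F5 | step 4 | β,γ-unsaturated C3 ketone (C3=O, C5=C6, C4–H) of the bicyclic ethyl acetal | CCOC1C[C@H]2C=CC(C)C(=O)[C@H]2O1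
F6 | step 8 | C3 allylic alcohol of methylene lactone 15 | O=C1C(=C)[C@H]2CC=C(C)[C@@H](O)[C@H]2O1
F7 | step 8 | C4–C5 epoxy alcohol, oxirane on the face of the C3 hydroxyl | O=C1C(=C)[C@H]2C[C@H]3O[C@@]3(C)[C@@H](O)[C@H]2O1
F8 | step 8 | chlorodiol lactone (C3–OH, C4–OH, C5–Cl; 17 without PMB) | O=C1C(=C)[C@H]2C[C@H](Cl)[C@@](C)(O)[C@@H](O)[C@H]2O1
F9 | step 16 | C3,C8-bis[2-(diphenoxyphosphoryl)propanoate] of 27 | CC(C)=CC[C@H](OC(=O)C(C)P(=O)(Oc2ccccc2)Oc2ccccc2)C(=C)[C@H]1C[C@H](Cl)[C@@](C)(O)[C@@H](OC(=O)C(C)P(=O)(Oc2ccccc2)Oc2ccccc2)[C@H]1O[Si](CC)(CC)CC
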